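Locants used: ring C1 (CHBr), C2 (CMe2), C3 (CHCl), C4 (=C), C5 (CHCl), C6 (CH2); side chain C1′ (=CH), C2′ (CH2Br).
Cuts, in retrosynthetic order: C3–Cl is cut with allylic transposition, giving a C3=C4 cyclohexene with a C1′ carbinol. The six-membered ring is then contracted by re-joining C3 to C5, giving a cyclopentane (C1, C2, C3, C5, C6) bridged by C4. The remaining cuts are C4–C3 and C4–C5 (chlorocarbenoid + cyclopentene), C1′–C2′ (ester + LiCH2Br), and C1–Br together with one C2–CH3 bond (bromonium-triggered methyl shift).
Enabling feature: C3–C4–C5 is an allyl triad whose central atom C4 carries only carbon and whose termini carry chlorine. This is a 2-substituted cyclohexenyl cation plus chloride, which is what the strained C3–C5 bond of an endo-6-chlorobicyclo[3.1.0]hexane releases on disrotatory opening.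
Forward: cyclopentenone → tertiary allylic alcohol → β-bromo ketone (CMe2–CHBr in place) → cyclopentene → bicyclo[3.1.0]hexane (adds C4, C1′) → bromomethyl carbinol (adds C2′) → ring expansion 5 → 6 (C5–Cl) → SNi′ (C3–Cl, E-alkene, allylic bromide).
Stereochemistry: a catalytic asymmetric methyl addition sets one carbinol centre, which is relayed to C1 because methyl migrates anti to Br. C1–Br sends the carbenoid to the opposite face, and the endo chloride returns on that face (C5). A CBS reduction sets C1′, which is transferred suprafacially to C3 and to the alkene geometry.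

Key step: step 8

Assumption: the sense of induction in steps 1 and 7 follows the accepted models for these catalysts; if it proved opposite, the antipodal ligand would be used.

Step 1
Reactants: 1 2-methylcyclopent-2-en-1-one
Product: 2 (R)-1,2-dimethylcyclopent-2-en-1-ol
Conditions: Me2Zn, Ti(OiPr)4, bis(hydroxycamphorsulfonamide) ligand of trans-cyclohexane-1,2-diamine (cat.), toluene/hexane, rt; aq NH4Cl
Reagents that add atoms: dimethylzinc, C[Zn]C
Why: Titanium-promoted catalytic enantioselective 1,2-addition of a dialkylzinc to a ketone, in which the chiral Ti bis(sulfonamide) complex distinguishes the substituted sp2 flank from the CH2 flank of a 2-substituted cyclic enone and so sets the tertiary carbinol centre.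

Step 2
Reactants: 2 (R)-1,2-dimethylcyclopent-2-en-1-ol
Product: 3 (S)-3-bromo-2,2-dimethylcyclopentan-1-one
Conditions: NBS, CH2Cl2, −40 → 0 °C
Reagents that add atoms: N-bromosuccinimide, O=C1CCC(=O)N1Br
Why: Halonium-induced semipinacol rearrangement of an allylic alcohol, in which Br+ adds to the face bearing the small, hydrogen-bonding OH, the carbinol methyl anti-periplanar to the tertiary C–Br bond migrates (the ring CH2 lies in the nodal plane and would give a cyclobutane), and the neopentyl C–Br stereocentre is thus set by chirality transfer with electrophilic bromine; a bromonium ion on the wrong face cannot lead to the ketone.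

Step 3
Reactants: 3 (S)-3-bromo-2,2-dimethylcyclopentan-1-one
Product: 4 (S)-4-bromo-5,5-dimethylcyclopent-1-en-1-yl trifluoromethanesulfonate
Conditions: KHMDS, THF, −78 °C; PhNTf2, −78 → 0 °C; aq NH4Cl
Reagents that add atoms: N-phenylbis(trifluoromethanesulfonimide), O=S(=O)(N(c1ccccc1)S(=O)(=O)C(F)(F)F)C(F)(F)F
Why: Enolate O-sulfonylation, in which enolisation can only occur at the CH2 flank because the other α-carbon is quaternary, a non-nucleophilic amide base avoids carbonyl addition (and thus Grob fragmentation of the γ-bromide), and no stereocentre is touched.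

Step 4
Reactants: 4 (S)-4-bromo-5,5-dimethylcyclopent-1-en-1-yl trifluoromethanesulfonate
Product: 5 (S)-4-bromo-3,3-dimethylcyclopent-1-ene
Conditions: Pd(OAc)2 (cat.), PPh3, HCO2H, Bu3N, DMF, 40 °C
Reagents that add atoms: none
Why: Palladium-catalysed formate reduction of an enol triflate, in which oxidative addition into the vinyl C–O bond is far faster than into an unactivated, neopentyl secondary C–Br bond and the buffered medium is too weakly basic for E2 loss of HBr.

Step 5
Reactants: 5 (S)-4-bromo-3,3-dimethylcyclopent-1-ene; 6 ethyl diazoacetate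
Product: 8 ethyl (1S,3S,5S,6S)-3-bromo-6-chloro-2,2-dimethylbicyclo[3.1.0]hexane-6-carboxylate (Cl endo, ester exo, cyclopropane anti to Br), via ethyl chlorodiazoacetate 7 (not isolated)
Conditions: 6, DBU, NCS, CH2Cl2, 0 °C, cold filtration; solution added slowly to 5, Rh2(esp)2 (cat.), CH2Cl2, 0 °C → rt
Reagents that add atoms: N-chlorosuccinimide, O=C1CCC(=O)N1Cl
Why: Rhodium-catalysed cyclopropanation with a halodiazoacetate under neutral conditions that spare the base-sensitive homoallylic bromide; the carbenoid attacks the alkene face opposite to C–Br, and the halogen plays the donor role as in donor/acceptor carbenoids, so the ester ends up anti to the ring (exo) and chlorine endo.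

Step 6
Reactants: 8 ethyl (1S,3S,5S,6S)-3-bromo-6-chloro-2,2-dimethylbicyclo[3.1.0]hexane-6-carboxylate
Product: 9 2-bromo-1-[(1S,3S,5S,6S)-3-bromo-6-chloro-2,2-dimethylbicyclo[3.1.0]hexan-6-yl]ethan-1-one
Conditions: CH2Br2, MeLi·LiBr (slow addition), THF/Et2O, −78 °C; AcOH, −78 °C
Reagents that add atoms: dibromomethane, BrCBr
Why: Acylation of a halomethyllithium by an ester, in which the carbenoid is made by fast Br/Li exchange in the presence of the ester and the tetrahedral adduct survives at −78 °C until the acid quench, so only one CH2Br unit is added and the alkyl and cyclopropyl halides are not exchanged.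

Step 7
Reactants: 9 2-bromo-1-[(1S,3S,5S,6S)-3-bromo-6-chloro-2,2-dimethylbicyclo[3.1.0]hexan-6-yl]ethan-1-one
Product: 10 (1R)-2-bromo-1-[(1S,3S,5S,6S)-3-bromo-6-chloro-2,2-dimethylbicyclo[3.1.0]hexan-6-yl]ethan-1-ol
Conditions: (R)-Me-CBS (cat.), BH3·SMe2, THF, −20 °C; MeOH
Reagents that add atoms: none
Why: Corey–Bakshi–Shibata reduction of an α-halo ketone under reagent control, with the fully substituted chlorocyclopropyl group as the large and CH2Br as the small substituent, which sets the R carbinol centre.

Step 8
Reactants: 10 (1R)-2-bromo-1-[(1S,3S,5S,6S)-3-bromo-6-chloro-2,2-dimethylbicyclo[3.1.0]hexan-6-yl]ethan-1-ol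
Product: 12 (1R)-2-bromo-1-[(4S,6S)-4-bromo-6-chloro-3,3-dimethylcyclohex-1-en-1-yl]ethan-1-ol, via cyclohexenyl cation chloride ion pair 11 (not isolated)
Conditions: chlorobenzene, 120 °C, sealed tube, base-washed glass
Reagents that add atoms: none
Why: Ionisation of the endo C–Cl bond is concerted with disrotatory cleavage of the bond shared by the two rings (two-electron cyclopropyl-to-allyl cation electrocyclic opening, Woodward–Hoffmann–DePuy rule), so release of the bicyclic strain inserts the bridge carbon into the cyclopentane and gives the 2-substituted cyclohexenyl cation 11. The closest known reaction type is the thermal isomerisation of endo-6-halobicyclo[3.1.0]hexanes to 3-halocyclohexenes. No ring is closed: the five-membered ring grows to six by scission of the zero-atom bridge. The one new stereocentre (C–Cl) is set by suprafacial collapse of the contact ion pair in a non-polar solvent, chloride returning on the face it left, which is the face formerly held by the cyclopropane and anti to C–Br; this is also the stereoelectronically preferred pseudo-axial attack on the conformer with equatorial bromine. Two selectivities are needed: only the endo-chloro epimer can open to a cis-allyl cation within a six-membered ring, which step 5 provides, and chloride must return to the terminus next to CH2 rather than to the one next to CMe2, which the gem-dimethyl group enforces sterically and which leaves the alkene at the neopentyl carbon, ready for step 9. The carbinol, whose O–H can hydrogen-bond to the departing geminal chloride, and both C–Br bonds are spectators under these neutral conditions.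

Step 9
Reactants: 12 (1R)-2-bromo-1-[(4S,6S)-4-bromo-6-chloro-3,3-dimethylcyclohex-1-en-1-yl]ethan-1-ol
Product: 14 (1S,3S,4E,5S)-1-bromo-4-(2-bromoethylidene)-3,5-dichloro-2,2-dimethylcyclohexane, via chlorosulfite ester 13 (not isolated)
Conditions: SOCl2, Et2O, 0 °C → rt (no base)
Reagents that add atoms: thionyl chloride, O=S(Cl)Cl
Why: SNi′ reaction of a secondary allylic alcohol with thionyl chloride in ether, in which the chlorosulfite collapses through a six-membered chair-like transition state with CH2Br equatorial (H inside) and delivers chlorine suprafacially to the ring terminus from the side of the C1′–O bond; for the R carbinol this is the face anti to the pseudo-axial methyl and syn to the existing C–Cl, so the axial C3–Cl centre and the E alkene (CH2Br trans to C3) are both set by 1,3-chirality transfer.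

Compound list
1 | 2-methylcyclopent-2-en-1-one | CC1=CCCC1=O | starting material
2 | (R)-1,2-dimethylcyclopent-2-en-1-ol | CC1=CCC[C@@]1(C)O | intermediate
3 | (S)-3-bromo-2,2-dimethylcyclopentan-1-one | CC1(C)[C@@H](Br)CCC1=O | intermediate
4 | (S)-4-bromo-5,5-dimethylcyclopent-1-en-1-yl trifluoromethanesulfonate | CC1(C)[C@@H](Br)CC=C1OS(=O)(=O)C(F)(F)F | intermediate
5 | (S)-4-bromo-3,3-dimethylcyclopent-1-ene | CC1(C)[C@@H](Br)CC=C1 | intermediate
6 | ethyl diazoacetate | CCOC(=O)C=[N+]=[N-] | starting material
7 | ethyl 2-chloro-2-diazoacetate | CCOC(=O)C(Cl)=[N+]=[N-] | intermediate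
8 | ethyl (1S,3S,5S,6S)-3-bromo-6-chloro-2,2-dimethylbicyclo[3.1.0]hexane-6-carboxylate | CC1(C)[C@@H](Br)C[C@H]2[C@@H]1[C@]2(Cl)C(=O)OCC | intermediate
9 | 2-bromo-1-[(1S,3S,5S,6S)-3-bromo-6-chloro-2,2-dimethylbicyclo[3.1.0]hexan-6-yl]ethan-1-one | CC1(C)[C@@H](Br)C[C@H]2[C@@H]1[C@]2(Cl)C(=O)CBr | intermediate
10 | (1R)-2-bromo-1-[(1S,3S,5S,6S)-3-bromo-6-chloro-2,2-dimethylbicyclo[3.1.0]hexan-6-yl]ethan-1-ol | CC1(C)[C@@H](Br)C[C@H]2[C@@H]1[C@]2(Cl)[C@@H](O)CBr | intermediate
11 | (5S)-5-bromo-2-[(1R)-2-bromo-1-hydroxyethyl]-4,4-dimethylcyclohex-2-en-1-ylium chloride, contact ion pair | CC1(C)[C@@H](Br)C[CH+]C([C@@H](O)CBr)=C1.[Cl-] | intermediate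
12 | (1R)-2-bromo-1-[(4S,6S)-4-bromo-6-chloro-3,3-dimethylcyclohex-1-en-1-yl]ethan-1-ol | CC1(C)[C@@H](Br)C[C@H](Cl)C([C@@H](O)CBr)=C1 | intermediate
13 | chlorosulfite ester of 12 | CC1(C)[C@@H](Br)C[C@H](Cl)C([C@@H](OS(=O)Cl)CBr)=C1 | intermediate
14 | (1S,3S,4E,5S)-1-bromo-4-(2-bromoethylidene)-3,5-dichloro-2,2-dimethylcyclohexane | CC1(C)[C@@H](Br)C[C@H](Cl)/C(=C\CBr)[C@@H]1Cl | target

Total step count: 9. Longest linear sequence: 9 steps (1 → 14); 6 enters in step 5.

Steps most likely to fail

Step 9. Chlorine may be delivered to the carbinol carbon (direct substitution) instead of to the hindered ring terminus next to CMe2. Ion-pair leakage may also erode the facial and E/Z fidelity. The fallback sets out from 10 and comes back at 14. Compound 10 is acetylated (Ac2O, pyridine) to the bromohydrin acetate F1. Zinc dust in ethanol effects reductive 1,2-elimination to the exo-vinyl endo-chloro bicycle F2. The same thermal ring expansion gives the chloro vinylcyclohexene F3. A BrCl equivalent (NBS, Et4NCl, MeNO2/CH2Cl2, low temperature) is then added 1,4 to the s-trans diene, with Br+ at the terminal CH2 and chloride pseudo-axially at the ring terminus anti to the axial methyl, to give 14. The alkene geometry then derives from the diene conformation and no longer from a carbinol centre.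

Step 2. The bromonium ion may form on the methyl-bearing face and be captured by the hydroxyl group. The tertiary allylic alcohol may ionise and dehydrate. Methyl is also a reluctant migrating group. The fallback sets out from 1 and comes back at 3. The antipodal ligand in step 1 gives (S)-1,2-dimethylcyclopent-2-en-1-ol F4. Hydroxyl-directed epoxidation (VO(acac)2, t-BuOOH) gives the syn epoxy alcohol F5. BF3·OEt2 triggers the epoxy alcohol semipinacol rearrangement (methyl shift anti to the tertiary C–O bond) to (R)-3-hydroxy-2,2-dimethylcyclopentan-1-one F6. Tf2O/2,6-lutidine gives the secondary triflate F7, and Bu4NBr displaces it with inversion to 3. The ring carbonyl disfavours ionisation and skeletal rearrangement in this displacement.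

Step 5. Carbenoid transfer to a cis-alkene flanked by a quaternary carbon may be slow relative to carbene dimerisation, and face or exo/endo selectivity may be imperfect. The fallback sets out from 5 and comes back at 12. Rh2(esp)2-catalysed transfer of a cationic carbyne equivalent from ethyl 2-diazo-2-(aryl-λ3-iodanyl)acetate triflate at low temperature gives a cyclopropyl iodane that opens at once. The planar cyclohexenyl cation makes the face of cyclopropanation irrelevant, and it is quenched pseudo-axially with Bu4NCl to the ring-expanded chloro ester F8. LiCH2Br as in step 6 gives the bromomethyl enone F9, and (R)-CBS reduction gives 12.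

Further compounds
F1 | step 9 | (1R)-2-bromo-1-[(1S,3S,5S,6S)-3-bromo-6-chloro-2,2-dimethylbicyclo[3.1.0]hexan-6-yl]ethyl acetate | CC1(C)[C@@H](Br)C[C@H]2[C@@H]1[C@]2(Cl)[C@@H](OC(C)=O)CBr
F2 | step 9 | 3-bromo-6-endo-chloro-6-exo-ethenyl-2,2-dimethylbicyclo[3.1.0]hexane (cyclopropane anti to Br) | CC1(C)[C@@H](Br)C[C@H]2[C@@H]1[C@]2(Cl)C=C
F3 | step 9 | (4S,6S)-4-bromo-6-chloro-1-ethenyl-3,3-dimethylcyclohex-1-ene | CC1(C)[C@@H](Br)C[C@H](Cl)C(C=C)=C1
F4 | step 2 | (S)-1,2-dimethylcyclopent-2-en-1-ol | CC1=CCC[C@]1(C)O
F5 | step 2 | 1,2-dimethyl-6-oxabicyclo[3.1.0]hexan-2-ol, epoxide oxygen and hydroxyl on the same face | C[C@@]12O[C@@H]1CC[C@]2(C)O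
F6 | step 2 | (R)-3-hydroxy-2,2-dimethylcyclopentan-1-one | CC1(C)[C@H](O)CCC1=O
F7 | step 2 | (R)-2,2-dimethyl-3-oxocyclopentyl trifluoromethanesulfonate | CC1(C)[C@H](OS(=O)(=O)C(F)(F)F)CCC1=O
F8 | step 5 | ethyl (4S,6S)-4-bromo-6-chloro-3,3-dimethylcyclohex-1-ene-1-carboxylate | CC1(C)[C@@H](Br)C[C@H](Cl)C(C(=O)OCC)=C1
F9 | step 5 | 2-bromo-1-[(4S,6S)-4-bromo-6-chloro-3,3-dimethylcyclohex-1-en-1-yl]ethan-1-one | CC1(C)[C@@H](Br)C[C@H](Cl)C(C(=O)CBr)=C1
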